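Numbering: ring A (cyclohexene) C1, C2, C3, C4, C16, C15; ring B (cyclopentane) C4, C5, C6, C7, C16; ring C (eleven-membered) C1, C15, C16, C7 to C14. Everything rests on a formal [3+2] disconnection of ring B. The precursor is a seven-membered dienyl lactone (O2–C8(=O)–C7=C16–C15=C1–C2) whose C2 carries a 1-methylcyclopropyl ketone (C3=O; C4, C5, C6). One iodide-relayed cascade joins C4 to C16 and C6 to C7, closing rings A and B and setting C4, C7 and C16 from C2. It exploits the C3 oxygen beside quaternary C4 and the C1=C15 alkene beside C16. Ring C is closed late by Nozaki–Hiyama–Kishi coupling.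

Key step: step 9

Remark (substituents): C17 is the methyl on C15, C18 the methyl on C4, C19 the exocyclic methylene on C8, C20 the methyl on C12; C9 bears the acetate, C2 and C3 the hydroxyls.
Remark (atom mapping): butenolide atoms C2, C3, C4, C5 become C16, C15, C1, C2 of the target; oxepinone atoms O1, C2, C3, C4, C5, C6, C7 become O2, C8, C7, C16, C15, C1, C2.
Remark (assumptions): the carbinol centre made in step 3 (future C3) is carried as both epimers because step 8 removes it; the BINOL antipode in step 3 and the sulfonamide-ligand antipode in step 16 are taken to be those that give 2R and 9R (the (S)-ligand is written in step 16 as a working assumption); C12 keeps the configuration of 3 throughout, and its CIP label changes from S to R only because C9 becomes oxygenated in step 15.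

Step 1
Reactants: 1 3-methyltetronic acid
Product: 2 butenolide enol triflate
Conditions: Tf2O, iPr2NEt, CH2Cl2, −78 °C
Reagents that add atoms: trifluoromethanesulfonic anhydride, O=S(=O)(OS(=O)(=O)C(F)(F)F)C(F)(F)F
Why: O-sulfonylation of the vinylogous acid gives the enol triflate needed for cross-coupling (standard activation of a tetronic acid).

Step 2
Reactants: 2 butenolide enol triflate; 3 (S)-β-citronellene
Product: 5 4-[(3S)-3,7-dimethyloct-6-en-1-yl]-3-methylfuran-2(5H)-one, via B-alkyl-9-BBN adduct 4 (not isolated)
Conditions: 3, 9-BBN, THF, 0 °C to rt; then 2, PdCl2(dppf) (5 mol %), AsPh3, K3PO4, DMF/H2O, 50 °C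
Reagents that add atoms: (S)-β-citronellene 3, C=C[C@@H](C)CCC=C(C)C (delivered as its 9-BBN adduct 4)
Why: 9-BBN hydroborates only the monosubstituted alkene and the primary alkylborane undergoes B-alkyl Suzuki–Miyaura coupling with the vinylogous acyl triflate, so that C12 comes unchanged from the chiral pool.

Step 3
Reactants: 5 citronellyl butenolide; 6 1-methylcyclopropane-1-carbaldehyde
Product: 8 (5R)-5-[hydroxy(1-methylcyclopropyl)methyl] butenolide (carbinol epimers), via 2-(trimethylsilyloxy)furan 7 (not isolated)
Conditions: Me3SiOTf, Et3N, CH2Cl2, 0 °C; then 6, Ti(OiPr)4/BINOL (20 mol %, whichever enantiomer leads to (5R)-8), Et2O, −20 °C; aq. HCl work-up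
Reagents that add atoms: 1-methylcyclopropane-1-carbaldehyde 6, CC1(C=O)CC1
Why: catalytic asymmetric vinylogous Mukaiyama aldol reaction at the furan γ-carbon (the α-carbon is blocked by the methyl), in which the BINOL–titanium complex selects the furan face and so sets C2 (R), the only stereocentre the later cascade needs.

Step 4
Reactants: 8 aldol adduct
Product: 9 triethylsilyl ether of 8
Conditions: Et3SiOTf, 2,6-lutidine, CH2Cl2, −78 to 0 °C
Reagents that add atoms: triethylsilyl trifluoromethanesulfonate, CC[Si](CC)(CC)OS(=O)(=O)C(F)(F)F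
Why: silylation of the hindered secondary alcohol so that it cannot compete with O2 in the ring expansion of step 6.

Step 5
Reactants: 9 silyl ether
Product: 10 lactol (2,5-dihydrofuran-2-ol, anomers)
Conditions: iBu2AlH (1.1 equiv), CH2Cl2, −78 °C; aq. potassium sodium tartrate; used crude
Reagents that add atoms: none
Why: partial reduction of the butenolide stops at the aluminium acetal at −78 °C and gives the lactol, which is kept free of acid to avoid dehydration to the furan.

Step 6
Reactants: 10 lactol; 11 ketenylidenetriphenylphosphorane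
Product: 12 seven-membered dienyl lactone (silyl ether)
Conditions: 11 (1.3 equiv), toluene, 90 °C
Reagents that add atoms: ketenylidenetriphenylphosphorane 11, O=C=C=P(c1ccccc1)(c1ccccc1)c1ccccc1
Why: the ring-opened (Z)-γ-hydroxy enal adds its O2–H across the cumulated ylide and the ester ylide so formed closes by intramolecular Wittig olefination (addition–Wittig cascade of hydroxy carbonyl compounds), the seven-membered ring enforcing the cis C7=C16 bond.

Step 7
Reactants: 12 silyl ether lactone
Product: 13 hydroxy lactone
Conditions: HF·pyridine, pyridine/THF, 0 °C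
Reagents that add atoms: none
Why: fluoride-mediated desilylation under buffered conditions that leave the dienyl lactone untouched.

Step 8
Reactants: 13 hydroxy lactone
Product: 14 cyclopropyl ketone (precursor of the key step)
Conditions: Dess–Martin periodinane, NaHCO3, CH2Cl2, 0 °C to rt
Reagents that add atoms: none
Why: buffered Dess–Martin oxidation of the secondary alcohol gives the ketone that activates the cyclopropane, without base that could epimerise C2.

Step 9
Reactants: 14 cyclopropyl ketone
Product: 17 tricyclic keto lactone (rings A and B closed), via iodomagnesium enolate 15 (not isolated), via bicyclic lactone enolate 16 (not isolated)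
Conditions: MgI2 (1.2 equiv), toluene/THF 5:1, 70 °C, 0.01 M, sealed tube
Reagents that add atoms: none
Why: Proposed new method: MgI2 chelated between the C3 ketone and the lactone ring oxygen lets iodide open the cyclopropane at a methylene carbon (homo-conjugate addition) to the tetrasubstituted enolate 15, C4 of which adds to C16 of the dienyl lactone to give ester enolate 16, and C7 of 16 then displaces the primary iodide at C6, which returns MgI2; the closest known reaction types are the MgI2-mediated formal [3+2] ring expansion of cyclopropyl carbonyl compounds with imines, the iodide-triggered halo-aldol of cyclopropyl ketones and Michael-initiated ring closure. Ring A closes in the 6-(enolendo)-exo-trig mode (C4–C16) and ring B in the 5-(enolexo)-exo-tet mode (C6–C7). C16 is controlled by C2, because the two-atom C3–C4 arm can bridge the seven-membered lactone only on the face that carries the C2–C3 bond; C7 is controlled by the lactone tether, which holds C8 on the face of O2 and so places H7 cis to H16; C4 is controlled by the last closure, since only the adduct with the iodoethyl arm on the lactone face can reach C7, leaving C18 cis to H16. The step is stereoconvergent, because both enolate geometries interconvert by re-closure to the cyclopropane and unproductive Michael adducts can revert, whereas the final alkylation is irreversible and the non-enolisable C3 ketone (quaternary C4, bridgehead C2) then locks every centre. The selectivity needed is C–C bond formation at C16 in preference to O-alkylation of 15 (dihydrofuran) and to iodide attack at C2, and the intramolecular six-ring Michael addition onto the chelated conjugated lactone is expected to secure it.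

Step 10
Reactants: 17 tricyclic keto lactone
Product: 18 hydroxy keto N-methoxy-N-methyl amide
Conditions: MeNHOMe·HCl, AlMe3, CH2Cl2, 0 °C to rt
Reagents that add atoms: N,O-dimethylhydroxylamine hydrochloride, CNOC.Cl
Why: aluminium amide aminolysis opens the bridged lactone to the Weinreb amide and frees the C2 hydroxyl, while the hindered, non-enolisable C3 ketone and the C7 centre are left alone.

Step 11
Reactants: 18 hydroxy keto amide
Product: 19 trans-2,3-diol
Conditions: Me4NBH(OAc)3, AcOH/MeCN 1:1, −30 °C
Reagents that add atoms: none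
Why: hydroxyl-directed Saksena–Evans reduction, in which the acetoxyborohydride bound to O2 delivers hydride to C3 on the face of the C2 hydroxyl (also the face away from the C18 methyl) and so sets C3 (R) trans to O2.

Step 12
Reactants: 19 diol
Product: 20 2,3-bis(triethylsilyl) ether
Conditions: Et3SiOTf (2.5 equiv), 2,6-lutidine, CH2Cl2, −78 to 0 °C
Reagents that add atoms: triethylsilyl trifluoromethanesulfonate, CC[Si](CC)(CC)OS(=O)(=O)C(F)(F)F
Why: silylation of both secondary hydroxyls protects them through the organometallic steps and leaves O9 as the only free hydroxyl at the acetylation stage.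

Step 13
Reactants: 20 bis-silyl amide
Product: 21 methyl ketone (C7–C8(=O)–C19H3)
Conditions: MeMgBr (3 equiv), THF, −20 to 0 °C; aq. NH4Cl
Reagents that add atoms: methylmagnesium bromide, C[Mg]Br
Why: Weinreb ketone synthesis, in which the chelated tetrahedral intermediate prevents over-addition and the non-basic work-up keeps the contra-thermodynamic C7 configuration.

Step 14
Reactants: 21 methyl ketone
Product: 22 alkenyl triflate (C8(OTf)=C19H2)
Conditions: KN(SiMe3)2, THF, −78 °C; then PhNTf2, −78 to −20 °C
Reagents that add atoms: N-phenylbis(trifluoromethanesulfonimide), O=S(=O)(N(c1ccccc1)S(=O)(=O)C(F)(F)F)C(F)(F)F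
Why: kinetic deprotonation takes the methyl hydrogen and not the hindered tertiary C7–H, and O-triflation of this terminal enolate gives the 1,1-disubstituted enol triflate.

Step 15
Reactants: 22 alkenyl triflate
Product: 24 C9 aldehyde, via vicinal diol 23 (not isolated)
Conditions: OsO4 (2 mol %), NaIO4 (4 equiv), 2,6-lutidine, dioxane/H2O 3:1, rt
Reagents that add atoms: sodium periodate, [Na+].[O-]I(=O)(=O)=O; osmium tetroxide (catalytic oxygen carrier), O=[Os](=O)(=O)=O
Why: Lemieux–Johnson cleavage, in which OsO4 dihydroxylates the unhindered trisubstituted chain alkene in preference to the shielded tetrasubstituted C1=C15 alkene and the electron-poor enol triflate, and periodate cleaves the diol to the aldehyde.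

Step 16
Reactants: 24 aldehyde alkenyl triflate
Product: 25 macrocyclic allylic alcohol (ring C closed)
Conditions: CrCl2 (8 equiv), NiCl2 (0.2 equiv), (S)-N-[2-(4-isopropyl-4,5-dihydrooxazol-2-yl)-6-methylphenyl]methanesulfonamide, Et3N, THF, rt, 2 mM, syringe-pump addition of 24
Reagents that add atoms: none
Why: Nozaki–Hiyama–Kishi macrocyclisation, in which the nickel-generated alkenylchromium at C8 adds chemoselectively to the aldehyde to form C8–C9 with the exocyclic methylene in place, the chiral sulfonamide–chromium complex selecting the aldehyde face to give C9 (R).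

Step 17
Reactants: 25 allylic alcohol
Product: 26 9-O-acetate
Conditions: Ac2O, DMAP, pyridine, CH2Cl2, rt
Reagents that add atoms: acetic anhydride, CC(=O)OC(C)=O
Why: acylation of the only free hydroxyl proceeds at oxygen with retention at C9.

Step 18
Reactants: 26 acetate bis-silyl ether
Product: 27 target
Conditions: HF·pyridine, pyridine/THF, 0 °C to rt
Reagents that add atoms: none
Why: fluoride cleavage of both triethylsilyl ethers releases the 2,3-diol without touching the allylic acetate.

Compound list
1 | 4-hydroxy-3-methylfuran-2(5H)-one (3-methyltetronic acid) | CC1=C(O)COC1=O | starting material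
2 | 4-methyl-5-oxo-2,5-dihydrofuran-3-yl trifluoromethanesulfonate | CC1=C(OS(=O)(=O)C(F)(F)F)COC1=O | intermediate
3 | (S)-β-citronellene, (3S)-3,7-dimethylocta-1,6-diene | C=C[C@@H](C)CCC=C(C)C | starting material
4 | 9-(3,7-dimethyloct-6-en-1-yl)-9-borabicyclo[3.3.1]nonane, methyl-bearing centre as in 3 | CC(C)=CCC[C@H](C)CCB1C2CCCC1CCC2 | intermediate
5 | 4-[(3S)-3,7-dimethyloct-6-en-1-yl]-3-methylfuran-2(5H)-one | CC1=C(CC[C@@H](C)CCC=C(C)C)COC1=O | intermediate
6 | 1-methylcyclopropane-1-carbaldehyde | CC1(C=O)CC1 | starting material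
7 | 4-[(3S)-3,7-dimethyloct-6-en-1-yl]-3-methyl-2-(trimethylsilyloxy)furan | Cc1c(CC[C@@H](C)CCC=C(C)C)coc1O[Si](C)(C)C | intermediate
8 | (5R)-4-[(3S)-3,7-dimethyloct-6-en-1-yl]-5-[hydroxy(1-methylcyclopropyl)methyl]-3-methylfuran-2(5H)-one, both carbinol epimers | CC1=C(CC[C@@H](C)CCC=C(C)C)[C@H](C(O)C2(C)CC2)OC1=O | intermediate
9 | (5R)-4-[(3S)-3,7-dimethyloct-6-en-1-yl]-3-methyl-5-[(1-methylcyclopropyl)(triethylsilyloxy)methyl]furan-2(5H)-one | CC1=C(CC[C@@H](C)CCC=C(C)C)[C@H](C(O[Si](CC)(CC)CC)C2(C)CC2)OC1=O | intermediate
10 | (5R)-4-[(3S)-3,7-dimethyloct-6-en-1-yl]-3-methyl-5-[(1-methylcyclopropyl)(triethylsilyloxy)methyl]-2,5-dihydrofuran-2-ol, anomers | CC1=C(CC[C@@H](C)CCC=C(C)C)[C@H](C(O[Si](CC)(CC)CC)C2(C)CC2)OC1O | intermediate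
11 | ketenylidenetriphenylphosphorane (Ph3P=C=C=O) | O=C=C=P(c1ccccc1)(c1ccccc1)c1ccccc1 | starting material
12 | (7R)-6-[(3S)-3,7-dimethyloct-6-en-1-yl]-5-methyl-7-[(1-methylcyclopropyl)(triethylsilyloxy)methyl]oxepin-2(7H)-one | O=C1C=CC(C)=C(CC[C@@H](C)CCC=C(C)C)[C@H](C(O[Si](CC)(CC)CC)C2(C)CC2)O1 | intermediate
13 | (7R)-6-[(3S)-3,7-dimethyloct-6-en-1-yl]-7-[hydroxy(1-methylcyclopropyl)methyl]-5-methyloxepin-2(7H)-one | O=C1C=CC(C)=C(CC[C@@H](C)CCC=C(C)C)[C@H](C(O)C2(C)CC2)O1 | intermediate
14 | (7R)-6-[(3S)-3,7-dimethyloct-6-en-1-yl]-5-methyl-7-(1-methylcyclopropane-1-carbonyl)oxepin-2(7H)-one | O=C1C=CC(C)=C(CC[C@@H](C)CCC=C(C)C)[C@H](C(=O)C2(C)CC2)O1 | intermediate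
15 | iodomagnesium enolate from ring opening of 14: C3(OMgI)=C4(CH3)(CH2CH2I) on C2 of the lactone, enolate geometry not fixed | O=C1C=CC(C)=C(CC[C@@H](C)CCC=C(C)C)[C@H](C(O[Mg]I)=C(C)CCI)O1 | intermediate
16 | bicyclic iodomagnesium lactone enolate: C4–C16 formed, C7=C8(OMgI), iodoethyl arm on C4 on the lactone face | CC(C)=CCC[C@H](C)CCC2=C(C)[C@@H]3C=C(O[Mg]I)O[C@H]2C(=O)[C@@]3(C)CCI | intermediate
17 | tricyclic keto lactone (2R,4S,7R,12S,16S): cis-fused rings A and B, C3 ketone, lactone O2–C8(=O) bridging C2 and C7, H7, H16 and C18 on one face, C1 bearing the C14–C9 chain capped as isopropylidene | CC(C)=CCC[C@H](C)CCC2=C(C)[C@@H]3[C@H]1CC[C@]3(C)C(=O)[C@@H]2OC1=O | intermediate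
18 | (2R,4S,7R,12S,16S) hydroxy keto amide: C2–OH, C3 ketone, C7–C8(=O)N(OCH3)CH3 | CC(C)=CCC[C@H](C)CCC2=C(C)[C@@H]3[C@H](C(=O)N(C)OC)CC[C@]3(C)C(=O)[C@@H]2O | intermediate
19 | (2R,3R,4S,7R,12S,16S) trans-2,3-diol amide | CC(C)=CCC[C@H](C)CCC2=C(C)[C@@H]3[C@H](C(=O)N(C)OC)CC[C@]3(C)[C@@H](O)[C@@H]2O | intermediate
20 | 2,3-bis(triethylsilyl) ether of 19 | CC(C)=CCC[C@H](C)CCC2=C(C)[C@@H]3[C@H](C(=O)N(C)OC)CC[C@]3(C)[C@@H](O[Si](CC)(CC)CC)[C@@H]2O[Si](CC)(CC)CC | intermediate
21 | methyl ketone: C7 bears acetyl (C8, C19), diol as bis(triethylsilyl) ether | CC(C)=CCC[C@H](C)CCC2=C(C)[C@@H]3[C@H](C(C)=O)CC[C@]3(C)[C@@H](O[Si](CC)(CC)CC)[C@@H]2O[Si](CC)(CC)CC | intermediate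
22 | alkenyl triflate: C7 bears C8(OSO2CF3)=C19H2 | CC(C)=CCC[C@H](C)CCC2=C(C)[C@@H]3[C@H](C(=C)OS(=O)(=O)C(F)(F)F)CC[C@]3(C)[C@@H](O[Si](CC)(CC)CC)[C@@H]2O[Si](CC)(CC)CC | intermediate
23 | vicinal diol from dihydroxylation of the chain alkene of 22 (C9 carbinol and tertiary carbinol, C9 epimers) | CC(C)(O)C(O)CC[C@H](C)CCC2=C(C)[C@@H]3[C@H](C(=C)OS(=O)(=O)C(F)(F)F)CC[C@]3(C)[C@@H](O[Si](CC)(CC)CC)[C@@H]2O[Si](CC)(CC)CC | intermediate
24 | C9 aldehyde of the alkenyl triflate (12R by CIP, same configuration as before) | O=CCC[C@H](C)CCC2=C(C)[C@@H]3[C@H](C(=C)OS(=O)(=O)C(F)(F)F)CC[C@]3(C)[C@@H](O[Si](CC)(CC)CC)[C@@H]2O[Si](CC)(CC)CC | intermediate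
25 | (2R,3R,4S,7R,9R,12R,16S) macrocyclic allylic alcohol: the target without the acetyl group, O2 and O3 as triethylsilyl ethers | C=C1[C@H](O)CC[C@H](C)CCC2=C(C)[C@@H]3[C@H]1CC[C@]3(C)[C@@H](O[Si](CC)(CC)CC)[C@@H]2O[Si](CC)(CC)CC | intermediate
26 | 9-O-acetate of 25 | C=C1[C@H](OC(C)=O)CC[C@H](C)CCC2=C(C)[C@@H]3[C@H]1CC[C@]3(C)[C@@H](O[Si](CC)(CC)CC)[C@@H]2O[Si](CC)(CC)CC | intermediate
27 | CNP0192310.3, (2R,3R,4S,7R,9R,12R,16S)-9-acetoxy-2,3-dihydroxy tricycle with C1=C15 and C8=C19 double bonds | C=C1[C@H](OC(C)=O)CC[C@H](C)CCC2=C(C)[C@@H]3[C@H]1CC[C@]3(C)[C@@H](O)[C@@H]2O | target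

Total step count: 18. Longest linear sequence: 18 steps (1 to 27); 3, 6 and 11 are bought and enter in steps 2, 3 and 6.

Steps most likely to fail

1. Step 9 (Proposed new method). What may go wrong: the ring-opened enolate may be consumed by O-alkylation to a dihydrofuran; iodide may displace the carboxylate at the allylic, keto-activated C2 and so scramble the only controlling stereocentre; or the Michael closure may be too slow at a temperature the lactone tolerates. The fallback makes the same two bonds stepwise by known reactions and sets out from 14. Me3SiI (made from Me3SiCl and NaI, with hexamethyldisilazane, MeCN/CH2Cl2, −20 °C) opens the cyclopropyl ketone to the γ-iodo trimethylsilyl enol ether F1. TiCl4 (CH2Cl2, −78 °C) then drives the intramolecular Mukaiyama–Michael addition to C16, and aqueous work-up should give the bicyclic iodoethyl keto lactone F2; only its C4 epimer with the iodoethyl arm on the lactone face can go on. LiN(SiMe3)2 (THF/DMPU, −78 to 0 °C) deprotonates only the lactone methylene, because the ketone is flanked by quaternary C4 and bridgehead C2, and 5-exo-tet alkylation closes ring B and comes back to the route at 17.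

2. Step 6. What may go wrong: the closed lactol may add to the ylide through its anomeric hydroxyl (a dead-end acylal ylide), or may lose water to the aromatic furan, before the ring-opened hydroxy enal on which the cascade depends is intercepted. The fallback sets out from 10. Wittig methylenation (Ph3P=CH2, THF, 0 °C) gives the (Z)-dienol F3, acryloyl chloride/iPr2NEt (CH2Cl2, −20 °C) gives the acrylate F4, and ring-closing metathesis (second-generation Grubbs catalyst, toluene, 80 °C, 2 mM) forms the C7=C16 bond and comes back to the route at 12.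

3. Step 16. What may go wrong: poor facial selectivity at C9 if the conformational bias of the closing eleven-membered ring overrides the ligand; slow closure that lets intermolecular coupling compete is countered by the high dilution. The fallback sets out from 25 obtained as a C9 epimer mixture. Oxidation (Dess–Martin periodinane, NaHCO3, CH2Cl2) gives the macrocyclic α-methylene ketone F5, and (S)-2-methyl-CBS-oxazaborolidine with BH3·SMe2 (THF, −30 °C; the alkenyl group acts as the large substituent) reduces it under reagent control to the 9R alcohol, coming back to the route at 25.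

Further compounds
F1 | step 9 | γ-iodo trimethylsilyl enol ether: (7R)-oxepinone 14 with the side chain C3(OSiMe3)=C4(CH3)CH2CH2I | O=C1C=CC(C)=C(CC[C@@H](C)CCC=C(C)C)[C@H](C(O[Si](C)(C)C)=C(C)CCI)O1
F2 | step 9 | bicyclic iodoethyl keto lactone: C4–C16 formed, C7 still CH2, iodoethyl arm on C4 on the lactone face | CC(C)=CCC[C@H](C)CCC2=C(C)[C@@H]3CC(=O)O[C@H]2C(=O)[C@@]3(C)CCI
F3 | step 6 | (Z)-dienol: C16 as a vinyl group cis to C2 on the C15=C1 bond, free C2 hydroxyl, C3 triethylsilyl ether | C=C/C(C)=C(/CC[C@@H](C)CCC=C(C)C)[C@@H](O)C(O[Si](CC)(CC)CC)C1(C)CC1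
F4 | step 6 | acrylate of F3 at O2 | C=C/C(C)=C(/CC[C@@H](C)CCC=C(C)C)[C@@H](OC(=O)C=C)C(O[Si](CC)(CC)CC)C1(C)CC1
F5 | step 16 | macrocyclic α-methylene ketone: 25 with C9 as a ketone | C=C1C(=O)CC[C@H](C)CCC2=C(C)[C@@H]3[C@H]1CC[C@]3(C)[C@@H](O[Si](CC)(CC)CC)[C@@H]2O[Si](CC)(CC)CC
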